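## Analysis of the target

The target 18, 2-hydroxy-4-[(2-hydroxy-4-methoxy-6-methylbenzoyl)oxy]-6-pentylbenzoic acid, is a depside: two benzene rings joined only by an aryl ester. It has no stereocentre and no ring to close. Ring A is a salicylic acid (C1 CO2H, C2 OH, C6 pentyl) whose C4 carries the ester oxygen. Ring B is a 2-hydroxy-4-methoxy-6-methylbenzoyl unit whose carbonyl carbon sits between a methyl group and an oxygen substituent. The aryl ester is an activated ester that base or nucleophiles cleave or transfer, so the last step cannot be basic. The ring A acid is a 2-hydroxy-6-alkylbenzoic acid that can lose CO2 in hot or strong acid, and two phenols and one carboxyl group must be kept apart from the coupling. The usual ester formation is hard here, because a weakly nucleophilic phenol (para to a carboxyl group) would have to attack a carbonyl carbon shielded on both sides. The strategy rests on ring A C4: its neighbours C3 and C5 both carry hydrogen, so in a ring A precursor with hydrogen at C4 this is the only C–H without an ortho substituent. Boron can therefore be placed there by steric control, and the ester can be made by forming the ring A C4–O bond from the carboxylate oxygen, which leaves the shielded ring B carbonyl carbon untouched.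

## Retrosynthetic reasoning

**18 to 17.** The last disconnection removes only protecting groups. The two phenols are masked as methoxymethyl ethers and the ring A carboxyl as a tert-butyl ester, as in 17. All three fall to anhydrous acid in one operation, which the aryl ester tolerates, whereas base would cleave it. Benzyl groups are not used on ring A, because their unhindered aryl C–H bonds would compete in the borylation further back.

**17 to 10 and 16.** The bond cut is ring A C4–O, not the acyl C–O bond of the ester. Cutting on the aryl side turns the hindered acid 16 into an oxygen nucleophile, and ring A becomes the aryl donor 10 with boron at C4. The forward reaction is an aerobic copper-promoted O-arylation of a carboxylic acid. It has to favour carboxylate arylation over protodeboronation, homocoupling and hydroxylation of 10. For that reason every other O–H is masked, and the copper source must carry no carboxylate counterion of its own, since such a counterion would be arylated in competition.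

**10 to 9 to 7 and 8.** The C4–B bond is cut next. Boronic acid 10 comes from the cyclic boronic ester 9 by cleavage of the diol. Ester 9 comes from arene 7 and diboron 8 by iridium-catalysed C–H borylation. In 7, C3 is flanked by the methoxymethoxy group and C5 by the pentyl chain, so only C4 is open. No electrophilic substitution would reach this position, which is meta to both donors.

**7 to 4 and 5.** The pentyl chain is cut between its first and second carbon. The methyl group of 4 lies ortho to the ester and is deprotonated to the benzylic lithium compound 6, which is alkylated by 1-iodobutane 5. The starting material then already holds the 1,2,3-substitution pattern of ring A, and the chain length is set by the choice of 5.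

**4 to 2 to 1.** Ether 4 is the methoxymethyl ether, made through the sodium phenoxide 3, of the tert-butyl ester 2 of commercial 2-hydroxy-6-methylbenzoic acid 1. The ester is put on first by alkylation at the carboxyl oxygen, which is not slowed by the two ortho groups. Its bulk then protects the carbonyl during the lithiation.

**16 to 14 to 12 to 11.** Acid 16 is obtained through its potassium salt 15 by saponification of methyl ester 14. Ester 14 is the methoxymethyl ether, made through the sodium phenoxide 13, of 12. Compound 12 is the 4-O-methyl ether of commercial methyl orsellinate 11. The C4 hydroxyl of 11 is not hydrogen-bonded and is the more acidic one, so it is methylated first and needs no protecting group to be told apart from the chelated C2 hydroxyl.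

## Alternatives that were turned down

**Alternative 1:** Ring B is folded from a chain, not bought. The disconnection cuts the ring B C1–C6 bond and opens ring B into a linear triketo ester already attached to the ring A C4 oxygen: benzyl 2-hydroxy-6-pentyl-4-[(3,5,7-trioxooctanoyl)oxy]benzoate A2. In the forward direction a mild amine base would bring about the aldol attack of chain C2 on the C7 ketone, and acid would dehydrate the adduct to benzyl 4-[(2,4-dihydroxy-6-methylbenzoyl)oxy]-2-hydroxy-6-pentylbenzoate A1.
- **For:** the ester is formed while the acyl carbon is still an unhindered aliphatic one, so the steric problem of ring B never arises. No transition metal is needed, and one step sets all of ring B. On these points it is stronger than the chosen route.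
- **Against:** A2 is an aryl ester of a β-keto acid, a class that loses its phenoxide readily through an acylketene. The chain has other ways to cyclise (Claisen attack of C6 on C1, or pyrone formation from the C5 enol oxygen onto C1). Both expel the ring A phenoxide, a good leaving group, and destroy the ester link. The preparation of A2 is itself a multistep chain assembly on a labile ester. A1 still needs selective methylation of the ring B C4 hydroxyl and a hydrogenolysis before it becomes 18.
- **Comparison:** the chosen strategy uses two finished, stable aromatic rings and puts its risk into one coupling of a known type.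

**Alternative 2:** The carboxyl carbon of ring A is added last. The disconnection cuts the ring A C1–carboxyl bond. In the forward direction 5-pentylbenzene-1,3-diol A5 is mono-acylated with 2-(benzyloxy)-4-methoxy-6-methylbenzoic acid A6 to give 3-hydroxy-5-pentylphenyl 2-(benzyloxy)-4-methoxy-6-methylbenzoate A4. The magnesium phenoxide of A4 is ortho-formylated (Casnati–Skattebøl type) to 4-formyl-3-hydroxy-5-pentylphenyl 2-(benzyloxy)-4-methoxy-6-methylbenzoate A3. Oxidation of the aldehyde to the acid and hydrogenolysis would finish the synthesis.
- **For:** A5 is cheap and already carries the pentyl group and both oxygens. Ring A needs no lateral alkylation, no borylation and no protecting group, and the step count is lower than here. On step economy this alternative is the stronger one.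
- **Against:** the free phenol of A4 has two ortho C–H positions, one between the hydroxyl and the pentyl group (wanted) and one between the hydroxyl and the acyloxy group. Magnesium chelation directs ortho over para but cannot tell these two apart. The mono-acylation of symmetrical A5 is statistical. Under the hot amine and magnesium phenoxide conditions the aryl ester can transfer between phenoxide oxygens. The hindered ester bond must still be formed by attack at the shielded carbonyl of A6.
- **Comparison:** the chosen strategy is longer, but the position of every substituent is fixed by a starting material or by ipso substitution at boron, so no isomer separation is planned.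

**Alternative 3:** Ring B is built by cycloaddition on an alkynoate already esterified to ring A. The disconnection cuts the ring B C1–C2 and C5–C6 bonds. In the forward direction benzyl 2-(benzyloxy)-4-(but-2-ynoyloxy)-6-pentylbenzoate A8 and 1,3-dimethoxy-1-(trimethylsilyloxy)buta-1,3-diene A9 are heated. The CH2 terminus of the diene bonds to the methyl-bearing alkyne carbon and the ketene acetal carbon to the ester-bearing one. Acid then aromatises the adduct with loss of the silyl group and one methoxy group to benzyl 2-(benzyloxy)-4-[(2-hydroxy-4-methoxy-6-methylbenzoyl)oxy]-6-pentylbenzoate A7.
- **For:** the polarisation of A9 fixes the ring B pattern. Ring B arrives with its C2 hydroxyl free and its C4 methoxy group in place, so it needs neither a protecting group nor a selective methylation. The ester is made from a small unhindered alkynoic acid. In these respects it is cleaner than the chosen route.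
- **Against:** a β-methyl alkynoate is a slow dienophile and needs prolonged heating. Under that heating the silyl ketene acetal A9 can decompose, add stepwise in a Mukaiyama–Michael manner, or attack the activated aryl ester carbonyl of A8. The ring A partner must have its C2 hydroxyl benzylated while the more reactive C4 hydroxyl stays free, which costs extra protecting group steps. A hydrogenolysis follows at the end.
- **Comparison:** the chosen strategy forms one C–O bond between two complete rings under mild conditions, and each ring is reached in few steps from a commercial benzoate.

Key step: step 9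

Remark: ring A denotes the benzoic acid ring of the target (C1 CO2H, C2 OH, C4 acyloxy, C6 pentyl) and ring B the 2-hydroxy-4-methoxy-6-methylbenzoyl ring. The target is achiral, so no step has to control configuration.

## Route

Step 1
Reactants: 1 2-hydroxy-6-methylbenzoic acid
Product: 2 tert-butyl 2-hydroxy-6-methylbenzoate
Conditions: Cl3CC(=NH)OtBu (2 equiv), CH2Cl2/cyclohexane, rt
Reagents that add atoms: tert-butyl 2,2,2-trichloroacetimidate, CC(C)(C)OC(=N)C(Cl)(Cl)Cl
Why: O-tert-butylation of a carboxylic acid with a trichloroacetimidate: the acid protonates the imidate and the carboxylate captures the tert-butyl cation, so the bond forms at oxygen and the two ortho groups do not slow it. The less acidic, hydrogen-bonded phenol does not activate the imidate without an added Lewis acid and should stay free.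

Step 2
Reactants: 2 tert-butyl 2-hydroxy-6-methylbenzoate
Product: 4 tert-butyl 2-(methoxymethoxy)-6-methylbenzoate, via sodium phenoxide 3 (not isolated)
Conditions: NaH, DMF, 0 °C; then MOMCl, 0 °C → rt
Reagents that add atoms: chloromethyl methyl ether, COCCl
Why: Williamson ether synthesis: NaH breaks the hydrogen bond to the ester carbonyl and the phenoxide displaces chloride from the reactive α-chloro ether. The tert-butyl ester is inert to the phenoxide.

Step 3
Reactants: 4 tert-butyl 2-(methoxymethoxy)-6-methylbenzoate; 5 1-iodobutane
Product: 7 tert-butyl 2-(methoxymethoxy)-6-pentylbenzoate, via benzylic lithium compound 6 (not isolated)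
Conditions: LiN(iPr)2 (LDA, commercial solution, 1.2 equiv), THF, −78 °C (4 added to the base); then 5 (1.5 equiv), −78 → −20 °C
Reagents that add atoms: none
Why: Lateral lithiation of an ortho-toluate followed by SN2 alkylation, as used for 6-alkylsalicylates: the ester stabilises the benzylic anion as an extended enolate, and the amide base is too hindered to add to the tert-butyl ester and too weak to metalate the ring next to the methoxymethoxy group. The primary iodide should alkylate the anion at carbon, turning the methyl group into the pentyl chain.

Step 4
Reactants: 7 tert-butyl 2-(methoxymethoxy)-6-pentylbenzoate; 8 bis(pinacolato)diboron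
Product: 9 tert-butyl 2-(methoxymethoxy)-6-pentyl-4-(4,4,5,5-tetramethyl-1,3,2-dioxaborolan-2-yl)benzoate
Conditions: [Ir(OMe)(cod)]2 (1.5 mol%), 4,4'-di-tert-butyl-2,2'-bipyridine (3 mol%), THF, 80 °C, N2
Reagents that add atoms: none
Why: Iridium-catalysed aromatic C–H borylation through a trivalent iridium tris(boryl) complex, which is governed by sterics and avoids C–H bonds next to a substituent. In 7, C3 is flanked by the methoxymethoxy group and C5 by the pentyl chain, so only C4 should react; the bipyridine ligand gives no ester- or ether-directed borylation.

Step 5
Reactants: 9 tert-butyl 2-(methoxymethoxy)-6-pentyl-4-(4,4,5,5-tetramethyl-1,3,2-dioxaborolan-2-yl)benzoate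
Product: 10 [4-(tert-butoxycarbonyl)-3-(methoxymethoxy)-5-pentylphenyl]boronic acid
Conditions: NaIO4 (3 equiv), NH4OAc (3 equiv), acetone/H2O, rt
Reagents that add atoms: water, O
Why: Oxidative deprotection of a pinacol boronic ester: periodate cleaves the pinacol released in the hydrolysis equilibrium to acetone and so drives the ester to the free boronic acid. The buffered, near-neutral medium should leave the methoxymethyl ether and the tert-butyl ester intact.

Step 6
Reactants: 11 methyl 2,4-dihydroxy-6-methylbenzoate (methyl orsellinate)
Product: 12 methyl 2-hydroxy-4-methoxy-6-methylbenzoate
Conditions: MeI (1.05 equiv), K2CO3, acetone, rt → 50 °C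
Reagents that add atoms: iodomethane, CI
Why: Selective Williamson O-methylation: the C4 hydroxyl is para to the ester, more acidic and not hydrogen-bonded, whereas the C2 hydroxyl is chelated to the carbonyl. One equivalent of the alkylating agent should therefore give the 4-monoether.

Step 7
Reactants: 12 methyl 2-hydroxy-4-methoxy-6-methylbenzoate
Product: 14 methyl 4-methoxy-2-(methoxymethoxy)-6-methylbenzoate, via sodium phenoxide 13 (not isolated)
Conditions: NaH, DMF, 0 °C; then MOMCl, 0 °C → rt
Reagents that add atoms: chloromethyl methyl ether, COCCl
Why: Williamson ether synthesis as in step 2: full deprotonation overcomes the chelation of the remaining phenol, and the phenoxide is alkylated at oxygen by the α-chloro ether.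

Step 8
Reactants: 14 methyl 4-methoxy-2-(methoxymethoxy)-6-methylbenzoate
Product: 16 4-methoxy-2-(methoxymethoxy)-6-methylbenzoic acid, via potassium carboxylate 15 (not isolated)
Conditions: KOH, DMSO/H2O, 85 °C; then aq. KHSO4, 0 °C, to pH 3–4
Reagents that add atoms: potassium hydroxide, [K+].[OH-]
Why: Saponification (BAC2) of a doubly ortho-substituted methyl benzoate, which needs poorly solvated hydroxide in aqueous DMSO and heat. The aryl methyl ether and the acetal are stable to base, and cold, brief acidification to pH 3–4 should liberate the acid without cleaving the methoxymethyl ether.

Step 9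
Reactants: 16 4-methoxy-2-(methoxymethoxy)-6-methylbenzoic acid; 10 [4-(tert-butoxycarbonyl)-3-(methoxymethoxy)-5-pentylphenyl]boronic acid
Product: 17 tert-butyl 4-{[4-methoxy-2-(methoxymethoxy)-6-methylbenzoyl]oxy}-2-(methoxymethoxy)-6-pentylbenzoate
Conditions: Cu(OTf)2 (40 mol%), pyridine (2 equiv), 4 Å molecular sieves, EtOAc, dry air, 45 °C; 10 (1.5 equiv) added in portions
Reagents that add atoms: none
Why: This is a Chan–Lam oxidative C–O coupling, the known copper-promoted O-arylation of carboxylic acids by arylboronic acids. Pyridine deprotonates 16 and the carboxylate binds divalent copper; the aryl group of 10 transmetalates from boron to this copper carboxylate, a second divalent copper oxidises the aryl copper carboxylate to trivalent copper, reductive elimination forms the ring A C4–O bond, and air returns monovalent copper to the divalent state. No ring is closed and no stereocentre is formed. The site is fixed because the bond forms ipso to boron, which step 4 placed at C4. Steric demand is low on both sides: C4 has hydrogen on both neighbours, and the bond is made at the carboxylate oxygen, one atom away from the doubly ortho-substituted carbonyl carbon, which is never attacked. Chemoselectivity requires that the carboxylate of 16 be the only oxygen nucleophile on copper: both phenols and the ring A carboxyl are masked, sieves and dry air keep water from hydroxylating 10, and Cu(OTf)2 replaces the customary Cu(OAc)2 because acetate is itself a carboxylate and would be arylated in competition to give the aryl acetate of ring A. Pyridine buffers the triflic acid released on carboxylate binding so that the methoxymethyl ethers and the tert-butyl ester should survive, and 10 is used in excess to offset protodeboronation (which returns 7) and biaryl homocoupling.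

Step 10
Reactants: 17 tert-butyl 4-{[4-methoxy-2-(methoxymethoxy)-6-methylbenzoyl]oxy}-2-(methoxymethoxy)-6-pentylbenzoate
Product: 18 2-hydroxy-4-[(2-hydroxy-4-methoxy-6-methylbenzoyl)oxy]-6-pentylbenzoic acid
Conditions: CF3CO2H/CH2Cl2 (1:4), H2O (5 equiv), 0 °C → rt
Reagents that add atoms: none
Why: Global acidolysis: the tert-butyl ester cleaves at the alkyl–oxygen bond through the tert-butyl cation, and the two aryl methoxymethyl acetals hydrolyse through oxocarbenium ions that the added water traps. The aryl ester has no cation-stabilising alkyl group and a shielded carbonyl, so it should persist, and the low temperature limits decarboxylation of the salicylic acid.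

## Compound list

1 | 2-hydroxy-6-methylbenzoic acid | Cc1cccc(O)c1C(=O)O | starting material
2 | tert-butyl 2-hydroxy-6-methylbenzoate | Cc1cccc(O)c1C(=O)OC(C)(C)C | intermediate
3 | sodium 2-(tert-butoxycarbonyl)-3-methylphenolate | Cc1cccc([O-])c1C(=O)OC(C)(C)C.[Na+] | intermediate (not isolated)
4 | tert-butyl 2-(methoxymethoxy)-6-methylbenzoate | COCOc1cccc(C)c1C(=O)OC(C)(C)C | intermediate
5 | 1-iodobutane | CCCCI | starting material
6 | tert-butyl 2-(lithiomethyl)-6-(methoxymethoxy)benzoate | [Li]Cc1cccc(OCOC)c1C(=O)OC(C)(C)C | intermediate (not isolated)
7 | tert-butyl 2-(methoxymethoxy)-6-pentylbenzoate | CCCCCc1cccc(OCOC)c1C(=O)OC(C)(C)C | intermediate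
8 | bis(pinacolato)diboron | CC1(C)OB(OC1(C)C)B1OC(C)(C)C(C)(C)O1 | starting material
9 | tert-butyl 2-(methoxymethoxy)-6-pentyl-4-(4,4,5,5-tetramethyl-1,3,2-dioxaborolan-2-yl)benzoate | CCCCCc1cc(B2OC(C)(C)C(C)(C)O2)cc(OCOC)c1C(=O)OC(C)(C)C | intermediate
10 | [4-(tert-butoxycarbonyl)-3-(methoxymethoxy)-5-pentylphenyl]boronic acid | CCCCCc1cc(B(O)O)cc(OCOC)c1C(=O)OC(C)(C)C | intermediate
11 | methyl 2,4-dihydroxy-6-methylbenzoate (methyl orsellinate) | COC(=O)c1c(C)cc(O)cc1O | starting material
12 | methyl 2-hydroxy-4-methoxy-6-methylbenzoate | COC(=O)c1c(C)cc(OC)cc1O | intermediate
13 | sodium 5-methoxy-2-(methoxycarbonyl)-3-methylphenolate | COC(=O)c1c(C)cc(OC)cc1[O-].[Na+] | intermediate (not isolated)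
14 | methyl 4-methoxy-2-(methoxymethoxy)-6-methylbenzoate | COCOc1cc(OC)cc(C)c1C(=O)OC | intermediate
15 | potassium 4-methoxy-2-(methoxymethoxy)-6-methylbenzoate | COCOc1cc(OC)cc(C)c1C(=O)[O-].[K+] | intermediate (not isolated)
16 | 4-methoxy-2-(methoxymethoxy)-6-methylbenzoic acid | COCOc1cc(OC)cc(C)c1C(=O)O | intermediate
17 | tert-butyl 4-{[4-methoxy-2-(methoxymethoxy)-6-methylbenzoyl]oxy}-2-(methoxymethoxy)-6-pentylbenzoate | CCCCCc1cc(OC(=O)c2c(C)cc(OC)cc2OCOC)cc(OCOC)c1C(=O)OC(C)(C)C | intermediate
18 | 2-hydroxy-4-[(2-hydroxy-4-methoxy-6-methylbenzoyl)oxy]-6-pentylbenzoic acid | CCCCCc1cc(OC(=O)c2c(C)cc(OC)cc2O)cc(O)c1C(=O)O | target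

## Step count and least certain steps

Total step count: 10 steps. Longest linear sequence: 7 steps (steps 1–5, 9 and 10); the ring B branch (steps 6–8) joins at step 9.

**Step 9 (key step).** The most likely failure is loss of the aryl boron partner before it reaches a copper carboxylate. This can happen by protodeboronation, by oxidative homocoupling, or by hydroxylation with adventitious water followed by diaryl ether formation. Transmetalation is slowed because boron sits para to an ester on an electron-poor ring. A second concern is partial loss of a methoxymethyl group if the buffering by pyridine is insufficient against the Lewis acidic copper triflate.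
Fallback: it sets out from 10 and returns at 17, and it forms the ester on the acyl side. Boronic acid 10 is oxidised with H2O2 and NaHCO3 in THF/H2O to tert-butyl 4-hydroxy-2-(methoxymethoxy)-6-pentylbenzoate F1. F1 is then esterified with acid 16 under carbodiimide activation (N,N'-dicyclohexylcarbodiimide, 4-(dimethylamino)pyridine, CH2Cl2, rt), the classical depside coupling. Attack at the shielded carbonyl is expected to be slow, but every group in both partners tolerates the conditions.

**Step 10.** The oxocarbenium and tert-butyl cations released in the acid may alkylate the electron-rich rings, above all ring B once its phenol is free. Prolonged exposure to strong acid may also cause decarboxylation of the ring A salicylic acid, and cleavage of the chelation-prone methoxymethyl ethers may stall.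
Fallback: it sets out from 17 and returns at 18, and it separates the two kinds of cleavage. Acid-catalysed transacetalisation in methanol (HCl generated from a little acetyl chloride, MeOH/THF, rt to 40 °C) removes both methoxymethyl groups as dimethoxymethane, which is not an electrophile toward the rings. The product is tert-butyl 2-hydroxy-4-[(2-hydroxy-4-methoxy-6-methylbenzoyl)oxy]-6-pentylbenzoate F2. F2 is then treated briefly with CF3CO2H in CH2Cl2 at 0 °C, where only the tert-butyl ester remains to be cleaved.

**Step 3.** The benzylic anion may add to the ester of unreacted 4 (self-condensation). Proton transfer between product and anion may lead to double alkylation, or alkylation may be incomplete if the anion aggregates.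
Fallback: it sets out from 4 and returns at 7, and it reverses the polarity of the benzylic carbon. Radical bromination (N-bromosuccinimide, light, PhCF3, rt, with solid K2CO3 as acid scavenger) gives tert-butyl 2-(bromomethyl)-6-(methoxymethoxy)benzoate F3. F3 is coupled with n-BuMgCl under Li2CuCl4 catalysis in THF at −78 °C, a copper-catalysed alkyl–benzyl coupling that the hindered tert-butyl ester should survive.

**Step 8.** Hydroxide attack on the doubly ortho-substituted ester may be too slow, and forcing it or acidifying carelessly may cost the methoxymethyl group.
Fallback: it sets out from 14 and returns at 16, and it passes through the aldehyde oxidation level, so no hydroxide has to add to the hindered ester. LiAlH4 in THF reduces 14 to [4-methoxy-2-(methoxymethoxy)-6-methylphenyl]methanol F4. MnO2 in CH2Cl2 oxidises F4 to 4-methoxy-2-(methoxymethoxy)-6-methylbenzaldehyde F5. A chlorite oxidation (NaClO2, NaH2PO4, 2-methylbut-2-ene, t-BuOH/H2O) converts F5 to acid 16 at a pH the acetal tolerates.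

## Further compounds

F1 | step 9 | tert-butyl 4-hydroxy-2-(methoxymethoxy)-6-pentylbenzoate | CCCCCc1cc(O)cc(OCOC)c1C(=O)OC(C)(C)C
F2 | step 10 | tert-butyl 2-hydroxy-4-[(2-hydroxy-4-methoxy-6-methylbenzoyl)oxy]-6-pentylbenzoate | CCCCCc1cc(OC(=O)c2c(C)cc(OC)cc2O)cc(O)c1C(=O)OC(C)(C)C
F3 | step 3 | tert-butyl 2-(bromomethyl)-6-(methoxymethoxy)benzoate | BrCc1cccc(OCOC)c1C(=O)OC(C)(C)C
F4 | step 8 | [4-methoxy-2-(methoxymethoxy)-6-methylphenyl]methanol | COCOc1cc(OC)cc(C)c1CO
F5 | step 8 | 4-methoxy-2-(methoxymethoxy)-6-methylbenzaldehyde | COCOc1cc(OC)cc(C)c1C=O
A1 | alternative 1 | benzyl 4-[(2,4-dihydroxy-6-methylbenzoyl)oxy]-2-hydroxy-6-pentylbenzoate | CCCCCc1cc(OC(=O)c2c(C)cc(O)cc2O)cc(O)c1C(=O)OCc1ccccc1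
A2 | alternative 1 | benzyl 2-hydroxy-6-pentyl-4-[(3,5,7-trioxooctanoyl)oxy]benzoate | CCCCCc1cc(OC(=O)CC(=O)CC(=O)CC(C)=O)cc(O)c1C(=O)OCc1ccccc1
A3 | alternative 2 | 4-formyl-3-hydroxy-5-pentylphenyl 2-(benzyloxy)-4-methoxy-6-methylbenzoate | CCCCCc1cc(OC(=O)c2c(C)cc(OC)cc2OCc2ccccc2)cc(O)c1C=O
A4 | alternative 2 | 3-hydroxy-5-pentylphenyl 2-(benzyloxy)-4-methoxy-6-methylbenzoate | CCCCCc1cc(O)cc(OC(=O)c2c(C)cc(OC)cc2OCc2ccccc2)c1
A5 | alternative 2 | 5-pentylbenzene-1,3-diol | CCCCCc1cc(O)cc(O)c1
A6 | alternative 2 | 2-(benzyloxy)-4-methoxy-6-methylbenzoic acid | Cc1cc(OC)cc(OCc2ccccc2)c1C(=O)O
A7 | alternative 3 | benzyl 2-(benzyloxy)-4-[(2-hydroxy-4-methoxy-6-methylbenzoyl)oxy]-6-pentylbenzoate | CCCCCc1cc(OC(=O)c2c(C)cc(OC)cc2O)cc(OCc2ccccc2)c1C(=O)OCc1ccccc1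
A8 | alternative 3 | benzyl 2-(benzyloxy)-4-(but-2-ynoyloxy)-6-pentylbenzoate | CCCCCc1cc(OC(=O)C#CC)cc(OCc2ccccc2)c1C(=O)OCc1ccccc1
A9 | alternative 3 | 1,3-dimethoxy-1-(trimethylsilyloxy)buta-1,3-diene | COC(=C)C=C(OC)O[Si](C)(C)C
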